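**Retrosynthetic overview**

1. Feature: ring A is a 2-substituted resorcinol diether. C1 (CO2H) lies between C2 (OMe) and C6 (O–ring B), C3 carries the (S)-acetoxyalkyl chain, and C4/C5 are unsubstituted. This is the pattern a vinylketene (C2–C5) and an alkynyl ether (C1, C6) deliver.
2. Target 34 ⇒ phenol 26 (C2 OH, C1 CH2OTBS, C3 CH(OTBDPS)CH2CHMe2, ring B carrying a dioxolane and OPMB). The late steps are O-methylation, Wittig on ring B's unmasked aldehyde, CH2OH → CO2H, silyl ether → acetate, and PMB removal.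
3. 26 ⇒ diazoketone 8 + ring B aryl ynol ether 21. Wolff rearrangement, [2+2] addition, 4-electron opening and 6-electron closure form C1–C2, C5–C6 and C2–C3 and close ring A. The diaryl ether oxygen is already in place on an sp carbon.
4. 8 ⇒ L-leucic acid 1 (stereocentre from the chiral pool) and ylide 5. 21 ⇒ creosol 9, trichloroethylene 14 and formaldehyde.
5. Ring order: ring B is present from the start (creosol); ring A is the only ring built (step 13).

Key step: step 13

Remark on the chemistry: the oxygen at the stereocentre is carried as a TBDPS ether and acetylated only after the C2 phenol of ring A is methylated, because a phenoxide ortho to a benzylic acetate would expel acetate through an ortho-quinone methide and erase the stereocentre; the diazoketone is made from the methyl enone by deacylative diazo transfer, because an enoyl chloride and diazomethane tend to give pyrazolines.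

**Route**

Step 1
Reactants: 1 L-leucic acid
Product: 2 methyl (S)-2-hydroxy-4-methylpentanoate
Conditions: MeOH, H2SO4 (cat.), reflux
Reagents that add atoms: methanol, CO
Why: Fischer esterification breaks no bond at the stereocentre, so the (S) configuration is kept.

Step 2
Reactants: 2 methyl (S)-2-hydroxy-4-methylpentanoate
Product: 3 methyl (S)-2-(tert-butyldiphenylsilyloxy)-4-methylpentanoate
Conditions: TBDPSCl, imidazole, DMF, rt
Reagents that add atoms: tert-butyl(chloro)diphenylsilane, CC(C)(C)[Si](Cl)(c1ccccc1)c1ccccc1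
Why: Imidazole-mediated O-silylation of a secondary alcohol installs a group that survives base, dilute aqueous acid and the benzannulation and cannot act as a leaving group next to a phenoxide.

Step 3
Reactants: 3 methyl (S)-2-(tert-butyldiphenylsilyloxy)-4-methylpentanoate
Product: 4 (S)-2-(tert-butyldiphenylsilyloxy)-4-methylpentanal
Conditions: i-Bu2AlH, CH2Cl2, −78 °C; aq. KNaC4H4O6 (potassium sodium tartrate)
Reagents that add atoms: none
Why: Partial ester reduction by i-Bu2AlH at −78 °C should stop at the aluminium hemiacetal, and the α-silyloxy aldehyde is configurationally stable when used at once.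

Step 4
Reactants: 4 (S)-2-(tert-butyldiphenylsilyloxy)-4-methylpentanal; 5 1-(triphenylphosphoranylidene)propan-2-one
Product: 6 (5S,3E)-5-(tert-butyldiphenylsilyloxy)-7-methyloct-3-en-2-one
Conditions: CH2Cl2, rt (or toluene, 60 °C)
Reagents that add atoms: none
Why: Wittig olefination with a stabilised acetonyl ylide should give the (E)-enone under neutral conditions that do not epimerise the α-silyloxy aldehyde.

Step 5
Reactants: 6 (5S,3E)-5-(tert-butyldiphenylsilyloxy)-7-methyloct-3-en-2-one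
Product: 8 (5S,3E)-5-(tert-butyldiphenylsilyloxy)-1-diazo-7-methyloct-3-en-2-one, via trifluoroacetyl diketone 7 (not isolated)
Conditions: LiN(SiMe3)2, THF, −78 °C; CF3CO2CH2CF3; aq. HCl work-up; then MsN3, Et3N, H2O, MeCN, rt
Reagents that add atoms: methanesulfonyl azide, CS(=O)(=O)N=[N+]=[N-]
Why: Detrifluoroacetylative (Regitz-type deacylative) diazo transfer: the kinetic α'-enolate of the methyl ketone is trifluoroacetylated to 7, and the sulfonyl azide then delivers N2 with loss of the trifluoroacetyl group, a sequence developed for α'-diazo enones.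

Step 6
Reactants: 9 creosol (2-methoxy-4-methylphenol)
Product: 11 2-hydroxy-3-methoxy-5-methylbenzaldehyde, via salicyl alcohol 10 (not isolated)
Conditions: MgCl2, Et3N, (CH2O)n, MeCN, reflux; aq. HCl work-up
Reagents that add atoms: formaldehyde (as paraformaldehyde), C=O
Why: Magnesium phenoxide-directed ortho-formylation can only occur at the single free ortho position, and a second formaldehyde oxidises salicyl alcohol 10 by hydride transfer.

Step 7
Reactants: 11 2-hydroxy-3-methoxy-5-methylbenzaldehyde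
Product: 12 2,3-dihydroxy-5-methylbenzaldehyde
Conditions: BBr3, CH2Cl2, −78 °C to rt; H2O
Reagents that add atoms: none
Why: Lewis acid cleavage of an aryl methyl ether by BBr3 is routine for ortho-vanillin-type aldehydes and leaves the formyl group intact.

Step 8
Reactants: 12 2,3-dihydroxy-5-methylbenzaldehyde
Product: 13 2-hydroxy-3-(4-methoxybenzyloxy)-5-methylbenzaldehyde
Conditions: NaH (2.2 equiv), DMSO, rt; PMBCl (1.0 equiv)
Reagents that add atoms: 4-methoxybenzyl chloride, COc1ccc(CCl)cc1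
Why: Williamson alkylation of the dianion: the 2-oxide is conjugated to and chelated by the formyl group, so one equivalent of halide should alkylate the more nucleophilic 3-oxide.

Step 9
Reactants: 13 2-hydroxy-3-(4-methoxybenzyloxy)-5-methylbenzaldehyde; 14 trichloroethylene
Product: 16 2-[(E)-1,2-dichloroethenyloxy]-3-(4-methoxybenzyloxy)-5-methylbenzaldehyde, via dichloroacetylene 15 (not isolated)
Conditions: K2CO3, DMF, 70 °C
Reagents that add atoms: none
Why: Base-induced elimination of trichloroethylene to dichloroacetylene 15 and anti addition of the phenoxide is the standard route from phenols to (E)-1,2-dichlorovinyl ethers, and the non-enolisable aldehyde tolerates it.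

Step 10
Reactants: 16 2-[(E)-1,2-dichloroethenyloxy]-3-(4-methoxybenzyloxy)-5-methylbenzaldehyde
Product: 17 2-[2-[(E)-1,2-dichloroethenyloxy]-3-(4-methoxybenzyloxy)-5-methylphenyl]-1,3-dioxolane
Conditions: TMSOCH2CH2OTMS, TMSOTf (cat.), CH2Cl2, −78 to −20 °C
Reagents that add atoms: 1,2-bis(trimethylsilyloxy)ethane, C[Si](C)(C)OCCO[Si](C)(C)C
Why: Noyori acetalisation at low temperature masks the aldehyde against butyllithium and is mild enough for the PMB ether and the dichlorovinyl ether.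

Step 11
Reactants: 17 2-[2-[(E)-1,2-dichloroethenyloxy]-3-(4-methoxybenzyloxy)-5-methylphenyl]-1,3-dioxolane
Product: 20 3-[2-(1,3-dioxolan-2-yl)-6-(4-methoxybenzyloxy)-4-methylphenoxy]prop-2-yn-1-ol, via chloroalkynyl ether 18 (not isolated), via lithium aryloxyacetylide 19 (not isolated)
Conditions: n-BuLi (2.2 equiv), THF, −78 to −40 °C; (CH2O)n, −78 °C to rt; aq. NH4Cl
Reagents that add atoms: formaldehyde (as paraformaldehyde), C=O
Why: Dehydrochlorination to 18 and chlorine–lithium exchange give acetylide 19 (the established dichlorovinyl ether route to alkynyl ethers), which adds to formaldehyde; at −78 °C the dichlorovinyl group should react faster than the PMB or acetal C–H bonds.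

Step 12
Reactants: 20 3-[2-(1,3-dioxolan-2-yl)-6-(4-methoxybenzyloxy)-4-methylphenoxy]prop-2-yn-1-ol
Product: 21 ring B ynol ether tert-butyl[3-[2-(1,3-dioxolan-2-yl)-6-(4-methoxybenzyloxy)-4-methylphenoxy]prop-2-ynyloxy]dimethylsilane
Conditions: TBSCl, imidazole, DMF, 0 °C to rt
Reagents that add atoms: tert-butyl(chloro)dimethylsilane, CC(C)(C)[Si](C)(C)Cl
Why: Standard O-silylation of a primary alcohol under basic conditions avoids the acid-induced rearrangement of the alkynyl ether carbinol to an acrylate.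

Step 13
Reactants: 8 (5S,3E)-5-(tert-butyldiphenylsilyloxy)-1-diazo-7-methyloct-3-en-2-one (1.3 equiv); 21 ring B ynol ether
Product: 26 ring A phenol 6-[(1S)-1-(tert-butyldiphenylsilyloxy)-3-methylbutyl]-2-[(tert-butyldimethylsilyloxy)methyl]-3-[2-(1,3-dioxolan-2-yl)-6-(4-methoxybenzyloxy)-4-methylphenoxy]phenol, via vinylketene 22 (not isolated), via vinylcyclobutenone 23 (not isolated), via dienylketene 24 (not isolated), via cyclohexadienone 25 (not isolated)
Conditions: hν (300 nm, Pyrex), degassed ClCH2CH2Cl, rt; then 80 °C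
Reagents that add atoms: none
Why: Irradiation expels N2 from 8 and the alkenyl group migrates (photochemical Wolff rearrangement) to give vinylketene 22, whose carbonyl carbon is attacked by the nucleophilic alkyne carbon of 21 (the one bearing CH2OTBS) in a [2+2] cycloaddition to 4-vinylcyclobutenone 23. Heating opens 23 by 4-electron electrocyclic cleavage to dienylketene 24, and ring A is closed by 6-electron electrocyclisation (C2–C3) to dienone 25, which tautomerises to phenol 26; in all, C1–C2, C5–C6 and C2–C3 are formed. The closest known reaction type is the photochemical (second-generation) Danheiser benzannulation of α'-diazo enones with alkoxy- and siloxyalkynes, and the aryloxyalkyne belongs to the same alkynyl ether class. No stereocentre is created: the sp3 centres of 23 and 25 are transient, and the (S) centre lies outside the reacting π system and is carried over unchanged. The step needs a single orientation of the [2+2] addition, which the polarisation of the ynol ether secures, placing C1 between C2–OH and C6–OAr. An aryl ynol ether has no C–H β to oxygen on an sp3 carbon, so it cannot fragment by retro-ene reaction at 80 °C.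

Step 14
Reactants: 26 ring A phenol
Product: 27 methyl ether tert-butyl[[3-[(1S)-1-(tert-butyldiphenylsilyloxy)-3-methylbutyl]-6-[2-(1,3-dioxolan-2-yl)-6-(4-methoxybenzyloxy)-4-methylphenoxy]-2-methoxyphenyl]methoxy]dimethylsilane
Conditions: MeI, K2CO3, DMF, rt
Reagents that add atoms: iodomethane, CI
Why: Williamson O-methylation of the hindered phenol with a small electrophile; both ortho benzylic oxygens are silyl ethers, so the phenoxide has no leaving group to expel and the stereocentre is safe.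

Step 15
Reactants: 27 methyl ether
Product: 28 2-[4-[(1S)-1-(tert-butyldiphenylsilyloxy)-3-methylbutyl]-2-(hydroxymethyl)-3-methoxyphenoxy]-3-(4-methoxybenzyloxy)-5-methylbenzaldehyde
Conditions: 1 M HCl (aq), THF, rt
Reagents that add atoms: water, O
Why: Acid-catalysed hydrolysis cleaves the aryl dioxolane and the primary TBS ether, while the far more acid-stable secondary TBDPS ether and the aryl PMB ether should survive dilute HCl.

Step 16
Reactants: 28 hydroxy aldehyde; 5 1-(triphenylphosphoranylidene)propan-2-one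
Product: 29 (E)-4-[2-[4-[(1S)-1-(tert-butyldiphenylsilyloxy)-3-methylbutyl]-2-(hydroxymethyl)-3-methoxyphenoxy]-3-(4-methoxybenzyloxy)-5-methylphenyl]but-3-en-2-one
Conditions: toluene, 80 °C
Reagents that add atoms: none
Why: Wittig olefination with the stabilised ylide should give the (E)-enone on ring B's aldehyde, the only aldehyde present at this stage, and tolerates the free primary alcohol.

Step 17
Reactants: 29 enone alcohol
Product: 30 3-[(1S)-1-(tert-butyldiphenylsilyloxy)-3-methylbutyl]-2-methoxy-6-[2-(4-methoxybenzyloxy)-4-methyl-6-[(E)-3-oxobut-1-enyl]phenoxy]benzaldehyde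
Conditions: Dess–Martin periodinane, CH2Cl2, rt
Reagents that add atoms: none
Why: Dess–Martin oxidation of the only free (primary benzylic) alcohol stops at the aldehyde and leaves the enone, silyl ether and PMB ether alone.

Step 18
Reactants: 30 silyloxy aldehyde
Product: 31 3-[(1S)-1-hydroxy-3-methylbutyl]-2-methoxy-6-[2-(4-methoxybenzyloxy)-4-methyl-6-[(E)-3-oxobut-1-enyl]phenoxy]benzaldehyde
Conditions: Bu4NF, AcOH (1:1), THF, rt to 40 °C
Reagents that add atoms: none
Why: Fluoride-induced Si–O cleavage, buffered with acetic acid to protect the enone and aldehyde from basic fluoride, leaves the C–O bond intact, so the (S) configuration is retained.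

Step 19
Reactants: 31 secondary alcohol
Product: 32 (1S)-1-[3-formyl-2-methoxy-4-[2-(4-methoxybenzyloxy)-4-methyl-6-[(E)-3-oxobut-1-enyl]phenoxy]phenyl]-3-methylbutyl acetate
Conditions: Ac2O, Et3N, DMAP (cat.), CH2Cl2, 0 °C to rt
Reagents that add atoms: acetic anhydride, CC(=O)OC(C)=O
Why: DMAP-catalysed acylation of the only hydroxyl group proceeds at oxygen with retention, and no phenol is free on ring A to endanger the benzylic acetate.

Step 20
Reactants: 32 acetoxy aldehyde
Product: 33 3-[(1S)-1-acetoxy-3-methylbutyl]-2-methoxy-6-[2-(4-methoxybenzyloxy)-4-methyl-6-[(E)-3-oxobut-1-enyl]phenoxy]benzoic acid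
Conditions: NaClO2, NaH2PO4, 2-methyl-2-butene, t-BuOH/H2O, rt
Reagents that add atoms: sodium chlorite, [Na+].[O-]Cl=O
Why: Pinnick oxidation should convert the hindered aryl aldehyde into the acid at about pH 4 without touching the enone, the benzylic acetate or the PMB ether, the alkene scavenging hypochlorous acid.

Step 21
Reactants: 33 PMB-protected acid
Product: 34 target 3-[(1S)-1-acetoxy-3-methylbutyl]-6-[2-hydroxy-4-methyl-6-[(E)-3-oxobut-1-enyl]phenoxy]-2-methoxybenzoic acid
Conditions: DDQ, CH2Cl2/aq. NaH2PO4–Na2HPO4 (pH 7), 0 °C to rt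
Reagents that add atoms: none
Why: Oxidative PMB cleavage by DDQ (hydride abstraction from the electron-rich benzyl group, then hydrolysis) runs under near-neutral conditions that should spare the acid-labile benzylic acetate, the enone and the carboxylic acid.

**Compound list**

1 | L-leucic acid, (S)-2-hydroxy-4-methylpentanoic acid | CC(C)C[C@H](O)C(=O)O | starting material
2 | methyl (S)-2-hydroxy-4-methylpentanoate | COC(=O)[C@H](CC(C)C)O | intermediate
3 | methyl (S)-2-(tert-butyldiphenylsilyloxy)-4-methylpentanoate | COC(=O)[C@H](CC(C)C)O[Si](c1ccccc1)(c1ccccc1)C(C)(C)C | intermediate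
4 | (S)-2-(tert-butyldiphenylsilyloxy)-4-methylpentanal | O=C[C@H](CC(C)C)O[Si](c1ccccc1)(c1ccccc1)C(C)(C)C | intermediate
5 | 1-(triphenylphosphoranylidene)propan-2-one | CC(=O)C=P(c1ccccc1)(c1ccccc1)c1ccccc1 | starting material
6 | (5S,3E)-5-(tert-butyldiphenylsilyloxy)-7-methyloct-3-en-2-one | CC(=O)/C=C/[C@H](CC(C)C)O[Si](c1ccccc1)(c1ccccc1)C(C)(C)C | intermediate
7 | (7S,5E)-7-(tert-butyldiphenylsilyloxy)-1,1,1-trifluoro-9-methyldec-5-ene-2,4-dione | O=C(CC(=O)/C=C/[C@H](CC(C)C)O[Si](c1ccccc1)(c1ccccc1)C(C)(C)C)C(F)(F)F | intermediate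
8 | (5S,3E)-5-(tert-butyldiphenylsilyloxy)-1-diazo-7-methyloct-3-en-2-one | [N-]=[N+]=CC(=O)/C=C/[C@H](CC(C)C)O[Si](c1ccccc1)(c1ccccc1)C(C)(C)C | intermediate
9 | creosol, 2-methoxy-4-methylphenol | COc1cc(C)ccc1O | starting material
10 | 2-(hydroxymethyl)-6-methoxy-4-methylphenol | COc1cc(C)cc(CO)c1O | intermediate
11 | 2-hydroxy-3-methoxy-5-methylbenzaldehyde | COc1cc(C)cc(C=O)c1O | intermediate
12 | 2,3-dihydroxy-5-methylbenzaldehyde | Cc1cc(O)c(O)c(C=O)c1 | intermediate
13 | 2-hydroxy-3-(4-methoxybenzyloxy)-5-methylbenzaldehyde | COc1ccc(COc2cc(C)cc(C=O)c2O)cc1 | intermediate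
14 | trichloroethylene | ClC=C(Cl)Cl | starting material
15 | dichloroacetylene | ClC#CCl | intermediate
16 | 2-[(E)-1,2-dichloroethenyloxy]-3-(4-methoxybenzyloxy)-5-methylbenzaldehyde | Cl/C=C(/Cl)Oc1c(OCc2ccc(OC)cc2)cc(C)cc1C=O | intermediate
17 | 2-[2-[(E)-1,2-dichloroethenyloxy]-3-(4-methoxybenzyloxy)-5-methylphenyl]-1,3-dioxolane | Cl/C=C(/Cl)Oc1c(OCc2ccc(OC)cc2)cc(C)cc1C1OCCO1 | intermediate
18 | 2-[2-(chloroethynyloxy)-3-(4-methoxybenzyloxy)-5-methylphenyl]-1,3-dioxolane | ClC#COc1c(OCc2ccc(OC)cc2)cc(C)cc1C1OCCO1 | intermediate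
19 | lithium [2-(1,3-dioxolan-2-yl)-6-(4-methoxybenzyloxy)-4-methylphenoxy]acetylide | [Li]C#COc1c(OCc2ccc(OC)cc2)cc(C)cc1C1OCCO1 | intermediate
20 | 3-[2-(1,3-dioxolan-2-yl)-6-(4-methoxybenzyloxy)-4-methylphenoxy]prop-2-yn-1-ol | OCC#COc1c(OCc2ccc(OC)cc2)cc(C)cc1C1OCCO1 | intermediate
21 | ring B ynol ether, tert-butyl[3-[2-(1,3-dioxolan-2-yl)-6-(4-methoxybenzyloxy)-4-methylphenoxy]prop-2-ynyloxy]dimethylsilane | CC(C)(C)[Si](C)(C)OCC#COc1c(OCc2ccc(OC)cc2)cc(C)cc1C1OCCO1 | intermediate
22 | vinylketene, (5S,3E)-5-(tert-butyldiphenylsilyloxy)-7-methylocta-1,3-dien-1-one | O=C=C/C=C/[C@H](CC(C)C)O[Si](c1ccccc1)(c1ccccc1)C(C)(C)C | intermediate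
23 | vinylcyclobutenone, 3-(ring B aryloxy)-2-[(TBS-oxy)methyl]-4-[(1E,3S)-3-(TBDPS-oxy)-5-methylhex-1-enyl]cyclobut-2-en-1-one (C4 unassigned) | O=C1C(CO[Si](C)(C)C(C)(C)C)=C(Oc2c(OCc3ccc(OC)cc3)cc(C)cc2C2OCCO2)C1/C=C/[C@H](CC(C)C)O[Si](c1ccccc1)(c1ccccc1)C(C)(C)C | intermediate
24 | dienylketene, (5E,7S)-3-(ring B aryloxy)-2-[(TBS-oxy)methyl]-7-(TBDPS-oxy)-9-methyldeca-1,3,5-trien-1-one, drawn as the C3=C4 isomer that cyclises | O=C=C(CO[Si](C)(C)C(C)(C)C)/C(Oc1c(OCc2ccc(OC)cc2)cc(C)cc1C1OCCO1)=C\C=C\[C@H](CC(C)C)O[Si](c1ccccc1)(c1ccccc1)C(C)(C)C | intermediate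
25 | cyclohexadienone, 6-[(1S)-1-(TBDPS-oxy)-3-methylbutyl]-3-(ring B aryloxy)-2-[(TBS-oxy)methyl]cyclohexa-2,4-dien-1-one (C6 unassigned) | O=C1C(CO[Si](C)(C)C(C)(C)C)=C(Oc2c(OCc3ccc(OC)cc3)cc(C)cc2C2OCCO2)C=CC1[C@H](CC(C)C)O[Si](c1ccccc1)(c1ccccc1)C(C)(C)C | intermediate
26 | ring A phenol, 6-[(1S)-1-(tert-butyldiphenylsilyloxy)-3-methylbutyl]-2-[(tert-butyldimethylsilyloxy)methyl]-3-[2-(1,3-dioxolan-2-yl)-6-(4-methoxybenzyloxy)-4-methylphenoxy]phenol | Oc1c([C@H](CC(C)C)O[Si](c2ccccc2)(c2ccccc2)C(C)(C)C)ccc(Oc2c(OCc3ccc(OC)cc3)cc(C)cc2C2OCCO2)c1CO[Si](C)(C)C(C)(C)C | intermediate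
27 | O-methyl ether of 26 | COc1c([C@H](CC(C)C)O[Si](c2ccccc2)(c2ccccc2)C(C)(C)C)ccc(Oc2c(OCc3ccc(OC)cc3)cc(C)cc2C2OCCO2)c1CO[Si](C)(C)C(C)(C)C | intermediate
28 | 2-[4-[(1S)-1-(tert-butyldiphenylsilyloxy)-3-methylbutyl]-2-(hydroxymethyl)-3-methoxyphenoxy]-3-(4-methoxybenzyloxy)-5-methylbenzaldehyde | COc1c([C@H](CC(C)C)O[Si](c2ccccc2)(c2ccccc2)C(C)(C)C)ccc(Oc2c(OCc3ccc(OC)cc3)cc(C)cc2C=O)c1CO | intermediate
29 | (E)-4-[2-[4-[(1S)-1-(tert-butyldiphenylsilyloxy)-3-methylbutyl]-2-(hydroxymethyl)-3-methoxyphenoxy]-3-(4-methoxybenzyloxy)-5-methylphenyl]but-3-en-2-one | COc1c([C@H](CC(C)C)O[Si](c2ccccc2)(c2ccccc2)C(C)(C)C)ccc(Oc2c(OCc3ccc(OC)cc3)cc(C)cc2/C=C/C(C)=O)c1CO | intermediate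
30 | 3-[(1S)-1-(tert-butyldiphenylsilyloxy)-3-methylbutyl]-2-methoxy-6-[2-(4-methoxybenzyloxy)-4-methyl-6-[(E)-3-oxobut-1-enyl]phenoxy]benzaldehyde | COc1c([C@H](CC(C)C)O[Si](c2ccccc2)(c2ccccc2)C(C)(C)C)ccc(Oc2c(OCc3ccc(OC)cc3)cc(C)cc2/C=C/C(C)=O)c1C=O | intermediate
31 | 3-[(1S)-1-hydroxy-3-methylbutyl]-2-methoxy-6-[2-(4-methoxybenzyloxy)-4-methyl-6-[(E)-3-oxobut-1-enyl]phenoxy]benzaldehyde | COc1c([C@H](CC(C)C)O)ccc(Oc2c(OCc3ccc(OC)cc3)cc(C)cc2/C=C/C(C)=O)c1C=O | intermediate
32 | (1S)-1-[3-formyl-2-methoxy-4-[2-(4-methoxybenzyloxy)-4-methyl-6-[(E)-3-oxobut-1-enyl]phenoxy]phenyl]-3-methylbutyl acetate | COc1c([C@H](CC(C)C)OC(C)=O)ccc(Oc2c(OCc3ccc(OC)cc3)cc(C)cc2/C=C/C(C)=O)c1C=O | intermediate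
33 | 3-[(1S)-1-acetoxy-3-methylbutyl]-2-methoxy-6-[2-(4-methoxybenzyloxy)-4-methyl-6-[(E)-3-oxobut-1-enyl]phenoxy]benzoic acid | COc1c([C@H](CC(C)C)OC(C)=O)ccc(Oc2c(OCc3ccc(OC)cc3)cc(C)cc2/C=C/C(C)=O)c1C(=O)O | intermediate
34 | CNP0281268.1, 3-[(1S)-1-acetoxy-3-methylbutyl]-6-[2-hydroxy-4-methyl-6-[(E)-3-oxobut-1-enyl]phenoxy]-2-methoxybenzoic acid | COc1c([C@H](CC(C)C)OC(C)=O)ccc(Oc2c(O)cc(C)cc2/C=C/C(C)=O)c1C(=O)O | target

**Step count and risks**

Total step count: 21. Longest linear sequence: 16 steps (creosol 9 to target 34, steps 6–21); the L-leucic acid branch (steps 1–5) joins at step 13.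

Steps most likely to fail:

1. Step 13. The short-lived vinylketene may dimerise or photodecompose faster than the hindered, only moderately nucleophilic aryloxyalkyne captures it, or the thermal stage may stall at the cyclobutenone. The fallback sets out from diazoketone 8 and comes back to the route at 28; it makes the diaryl ether after ring A instead of before.
   - The same irradiation and heating is run with triisopropyl[3-(tert-butyldimethylsilyloxy)prop-1-ynyloxy]silane F1, a member of the best-established alkyne class. F1 is made from commercial ethyl (tert-butyldimethylsilyloxy)acetate by Kowalski ynolate formation (LiCHBr2, then n-BuLi) and O-silylation with i-Pr3SiCl.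
   - This should give 6-[(1S)-1-(tert-butyldiphenylsilyloxy)-3-methylbutyl]-2-[(tert-butyldimethylsilyloxy)methyl]-3-(triisopropylsilyloxy)phenol F2.
   - MeI/K2CO3 converts it into the methyl ether F3.
   - One equivalent of Bu4NF at −20 °C cleaves only the aryl silyl ether, giving 4-[(1S)-1-(tert-butyldiphenylsilyloxy)-3-methylbutyl]-2-[(tert-butyldimethylsilyloxy)methyl]-3-methoxyphenol F4.
   - Buchwald–Hartwig-type C–O coupling (Pd(OAc)2, t-BuXPhos, K3PO4, toluene, 100 °C) joins F4 to 2-formyl-6-(4-methoxybenzyloxy)-4-methylphenyl trifluoromethanesulfonate F5, prepared from phenol 13 with Tf2O and pyridine.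
   - The product is the silylated diaryl ether aldehyde F6, whose primary silyl ether is hydrolysed with 1 M HCl in THF to give 28.

2. Step 11. Butyllithium may attack the PMB benzylic or acetal C–H bonds, trapping by solid paraformaldehyde may be incomplete, and the aryloxypropargyl alcohol may rearrange to an acrylate on work-up. The fallback sets out from phenol 13 and comes back at ynol ether 21 without any organolithium.
   - 13 is acetalised (TMSOCH2CH2OTMS, cat. TMSOTf, then K2CO3/MeOH to free the phenol) to 2-(1,3-dioxolan-2-yl)-6-(4-methoxybenzyloxy)-4-methylphenol F7.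
   - Copper-catalysed C–O coupling (CuI, 2,2'-bipyridine, K3PO4, toluene, 110 °C) joins F7 to tert-butyl(3,3-dibromoprop-2-enyloxy)dimethylsilane F8, made by Corey–Fuchs dibromo-olefination of commercial (tert-butyldimethylsilyloxy)acetaldehyde.
   - This should give the (Z)-1-bromo enol ether F9, and anti dehydrobromination with KOt-Bu gives 21.

3. Step 21. Cleavage of an aryl PMB ether by DDQ is slow, and the excess oxidant may over-oxidise the liberated electron-rich ring B phenol or form persistent charge-transfer adducts at the last step. The fallback sets out from aldehyde 30 and comes back at target 34; it removes the PMB group by acid before any acid-labile benzylic acetate exists.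
   - TFA with anisole in CH2Cl2 at 0 °C gives the ring B phenol F10.
   - Bu4NF/AcOH gives the phenol–alcohol F11.
   - Ac2O/Et3N/DMAP gives the diacetate F12.
   - Pinnick oxidation gives the diacetate acid F13.
   - Chemoselective methanolysis of the aryl acetate (NaHCO3, MeOH/H2O, rt), which leaves the hindered alkyl acetate alone, gives 34.

Further compounds
F1 | step 13 | triisopropyl[3-(tert-butyldimethylsilyloxy)prop-1-ynyloxy]silane | CC(C)[Si](OC#CCO[Si](C)(C)C(C)(C)C)(C(C)C)C(C)C
F2 | step 13 | 6-[(1S)-1-(tert-butyldiphenylsilyloxy)-3-methylbutyl]-2-[(tert-butyldimethylsilyloxy)methyl]-3-(triisopropylsilyloxy)phenol | Oc1c([C@H](CC(C)C)O[Si](c2ccccc2)(c2ccccc2)C(C)(C)C)ccc(O[Si](C(C)C)(C(C)C)C(C)C)c1CO[Si](C)(C)C(C)(C)C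
F3 | step 13 | O-methyl ether of F2 | COc1c([C@H](CC(C)C)O[Si](c2ccccc2)(c2ccccc2)C(C)(C)C)ccc(O[Si](C(C)C)(C(C)C)C(C)C)c1CO[Si](C)(C)C(C)(C)C
F4 | step 13 | 4-[(1S)-1-(tert-butyldiphenylsilyloxy)-3-methylbutyl]-2-[(tert-butyldimethylsilyloxy)methyl]-3-methoxyphenol | COc1c([C@H](CC(C)C)O[Si](c2ccccc2)(c2ccccc2)C(C)(C)C)ccc(O)c1CO[Si](C)(C)C(C)(C)C
F5 | step 13 | 2-formyl-6-(4-methoxybenzyloxy)-4-methylphenyl trifluoromethanesulfonate | COc1ccc(COc2cc(C)cc(C=O)c2OS(=O)(=O)C(F)(F)F)cc1
F6 | step 13 | 2-[4-[(1S)-1-(tert-butyldiphenylsilyloxy)-3-methylbutyl]-2-[(tert-butyldimethylsilyloxy)methyl]-3-methoxyphenoxy]-3-(4-methoxybenzyloxy)-5-methylbenzaldehyde | COc1c([C@H](CC(C)C)O[Si](c2ccccc2)(c2ccccc2)C(C)(C)C)ccc(Oc2c(OCc3ccc(OC)cc3)cc(C)cc2C=O)c1CO[Si](C)(C)C(C)(C)C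
F7 | step 11 | 2-(1,3-dioxolan-2-yl)-6-(4-methoxybenzyloxy)-4-methylphenol | COc1ccc(COc2cc(C)cc(C3OCCO3)c2O)cc1
F8 | step 11 | tert-butyl(3,3-dibromoprop-2-enyloxy)dimethylsilane | CC(C)(C)[Si](C)(C)OCC=C(Br)Br
F9 | step 11 | (Z)-1-bromo-3-(tert-butyldimethylsilyloxy)prop-1-enyl ether of F7 | CC(C)(C)[Si](C)(C)OC/C=C(\Br)Oc1c(OCc2ccc(OC)cc2)cc(C)cc1C1OCCO1
F10 | step 21 | 3-[(1S)-1-(tert-butyldiphenylsilyloxy)-3-methylbutyl]-6-[2-hydroxy-4-methyl-6-[(E)-3-oxobut-1-enyl]phenoxy]-2-methoxybenzaldehyde | COc1c([C@H](CC(C)C)O[Si](c2ccccc2)(c2ccccc2)C(C)(C)C)ccc(Oc2c(O)cc(C)cc2/C=C/C(C)=O)c1C=O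
F11 | step 21 | 3-[(1S)-1-hydroxy-3-methylbutyl]-6-[2-hydroxy-4-methyl-6-[(E)-3-oxobut-1-enyl]phenoxy]-2-methoxybenzaldehyde | COc1c([C@H](CC(C)C)O)ccc(Oc2c(O)cc(C)cc2/C=C/C(C)=O)c1C=O
F12 | step 21 | (1S)-1-[4-[2-acetoxy-4-methyl-6-[(E)-3-oxobut-1-enyl]phenoxy]-3-formyl-2-methoxyphenyl]-3-methylbutyl acetate | COc1c([C@H](CC(C)C)OC(C)=O)ccc(Oc2c(OC(C)=O)cc(C)cc2/C=C/C(C)=O)c1C=O
F13 | step 21 | 3-[(1S)-1-acetoxy-3-methylbutyl]-6-[2-acetoxy-4-methyl-6-[(E)-3-oxobut-1-enyl]phenoxy]-2-methoxybenzoic acid | COc1c([C@H](CC(C)C)OC(C)=O)ccc(Oc2c(OC(C)=O)cc(C)cc2/C=C/C(C)=O)c1C(=O)O
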